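Remark on numbering: germacrane numbering is used for all ring compounds. C1–C10 form the carbocycle, C14 is the methyl on C10, C15 the methyl on C4, and C11, C12 (carbonyl) and C13 (acetoxymethyl) are the lactone carbons.

## Analysis of the target

Target 24 is a germacranolide: a ten-membered carbocycle (C1–C10) fused at C6–C7 to a butenolide (O on C6, C12=O, C11=C7), with C11 carrying the acetoxymethyl carbon C13. The ring bears two trans-epoxides, C1–C10 and C4–C5, each with a methyl-bearing quaternary carbon, and at C8 an ester of the chlorohydrin acid 22. There are seven stereocentres: C1 (R), C4 (R), C5 (R), C6 (S), C8 (S) and C10 (R) on the ring, and the carbinol carbon of the side chain (R). The C5–O and C6–O bonds are syn, and the C6–O and C8–O bonds are 1,3-syn across the sp2 carbon C7. Both epoxides are acid-labile, and as long as the C1=C10 alkene is present an activated 4,5-epoxide can be attacked across the ring. Base is also a hazard: C6–H is γ to the lactone carbonyl and next to an epoxide, C13 carries an allylic acetate, and the chlorohydrin ester can close to a glycidate. The difficulty lies in closing the ten-membered ring with E geometry at C1=C10, setting C6 relative to C5, and building a tetrasubstituted butenolide between two oxygenated carbons under mild conditions. The plan rests on C6 and C8, two oxygenated carbons that flank C7: without C11, the unit C6(OH)–C7H2–C8(=O) is a β-hydroxy ketone, and a 2-isoxazoline spanning C6–C7–C8 is its masked form, whose formation across the chain also closes the carbocycle.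

## Retrosynthetic reasoning

**24 to 23.** The two C–O bonds of the 1,10-epoxide are cut first, giving alkene 23. The C1=C10 alkene is the only electron-rich double bond in 23, so a peracid can address it alone, and putting it in last keeps the diepoxide away from every earlier reagent. The forward step has to attack the outer face of the E-cycloalkene that leads to 1R,10R.

**23 to 21 and 22.** The ester C–O bond at C8 is cut. This keeps the chlorohydrin acid 22, which brings its own stereocentre, out of all reductive and basic steps. The forward step is an acylation of a hindered allylic alcohol with retention at C8.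

**21 to 20.** The C8–H bond is cut, giving ketone 20. A ketone at C8 is what the butenolide construction needs, and reduction then sets C8 under control of the ring.

**20 to 17, then 14 and 16.** The C7=C11 bond is cut as an aldol condensation and the O6–C12 bond as an ester. Tying the electrophile to the C6 oxygen is the only handle that distinguishes C7 from C9, the other α-carbon of the C8 ketone, because only C7 can close a five-membered ring. The keto acid 16 brings C11, C12 and C13 with the acetate already in place.

**14 to 13.** The C8 carbonyl and the C6 hydroxyl are reconnected through nitrogen as the N–O bridge of isoxazoline 13. Reductive N–O cleavage is the forward step and leaves C6 untouched.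

**13 to 11 (through 12).** The C7–C8 and O–C6 bonds are cut together. This is the key disconnection: one concerted cycloaddition of nitrile oxide 12 onto the vinyl group closes the ten-membered ring, installs both oxygens of the C6/C8 pattern at the right oxidation level and sets C6 next to the existing epoxide. The forward step has to close a strained ring faster than the dipole dimerises and has to choose one face of the vinyl group.

**11 to 6 and 7.** The C8–C9 bond is cut to enal 6 and nitromethane 7, by way of nitrodiene 10. Direct C-alkylation of the anion of 7 was not adopted, because nitronates react with allylic halides largely at oxygen, and the allylation catalysed by zerovalent palladium that avoids this would ionise the vinyl epoxide. Henry addition, dehydration and conjugate reduction add the same carbon without either problem.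

**6 to 4 (through 5).** The C9–O bond is cut. Allylic oxidation of the E-methyl group of 4 places oxygen at C9 and keeps the E geometry that the ring needs.

**4 to 1 (through 3 and 2).** The C6=C7 bond is cut to aldehyde 3, and the epoxide is traced to geraniol 1. Sharpless epoxidation sets C4 and C5 by catalyst control, and all later ring stereocentres are set relative to them.

**16 to 15.** The C13–O bond is cut. Carboxylate displacement on bromopyruvic acid 15 gives the keto acid in one step.

## Alternatives that were turned down

**Alternative 1:** The ring is traced back across C6–C7 to the thirteen-membered diallylic ether A2, in which C6 and C12 are joined through oxygen. In the forward direction C6 of A2 is lithiated and the carbanion undergoes a [2,3]-Wittig shift, which forms C6–C7, contracts the ring to cyclodecadienol A1 and leaves a C6 hydroxyl and an exocyclic C11=C12 methylene.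
- For it: a thirteen-membered ether is much easier to close than a ten-membered carbocycle, the contraction is a concerted low-temperature step, C6 and C7 are set together, and C11–C13 are already on C7. On the ring-forming event itself this plan is stronger than the chosen one. The C6 hydroxyl of A1 could also direct the later 4,5-epoxidation.
- Against it for 24: C7 arrives sp3. To reach the C7=C11 butenolide, C12 must be raised from a methylene to the carboxyl level and the double bond moved into the fused position, which takes several redox steps on a sensitive diene. A diallylic ether can be deprotonated on either side of oxygen, and a [1,2]-shift competes. The only stereocentre before the shift is C8, so the absolute configuration of C6 and C7 rests on a remote centre. Both epoxides still have to be introduced afterwards.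
- Comparison: the chosen route takes its absolute configuration from a catalytic epoxidation and delivers C6–O, C8=O and the 4,5-epoxide directly from the key step, at the price of a less secure ring closure.

**Alternative 2:** The C1=C10 alkene and a C6 carbonyl are traced back to the trans-decalin hydroxy acid A4, in which C1 and C6 are still bonded and C10 carries the carboxyl group. In the forward direction anodic oxidation of the carboxylate of A4 expels CO2, and the tertiary C10 cation is quenched by fragmentation of the C1–C6 bond, pushed by the C6 hydroxyl. This gives cyclodecenone ketal A3.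
- For it: no macrocyclisation is needed, since the ring is released from a six-six system that can be built with full stereocontrol, and the E geometry follows from the ring fusion. After reduction of the C6 ketone and unmasking of the C7 ketal, the α-hydroxy ketone would allow the standard intramolecular Horner–Wadsworth–Emmons closure of the butenolide onto a C7 ketone. On ring formation and on butenolide construction this plan is stronger than the chosen one.
- Against it for 24: A3 has no oxygen at C4 or C5. C4 is a saturated methine, so the 4,5-epoxide would need a dehydrogenation and a later epoxidation, and the C4 stereocentre made in the decalin is destroyed. The cation must fragment and not be trapped or lose a proton, in the presence of a silyl ether and a ketal. A4 carries five stereocentres, of which three vanish in the key step.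
- Comparison: the chosen route is shorter and keeps every stereocentre it makes.

**Alternative 3:** The C8–C9 bond is cut, leading back to allylsilane aldehyde A6, in which the butenolide with its acetoxymethyl group is complete and C8 is an aldehyde on C7. In the forward direction a boron Lewis acid activates the aldehyde and the C9 terminus of the allylsilane attacks it, forming C8–C9 and the C10=C1 alkene with loss of silicon. This gives the 8-hydroxy germacradienolide A5.
- For it: A5 is only an acylation and two epoxidations away from 24, so the endgame is shorter than in the chosen route, and the butenolide problem is solved before the ring is closed.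
- Against it for 24: a Lewis-acid-driven closure of a ten-membered ring has no concerted tether to help it, and protodesilylation or ionisation of the allylic acetate compete. The geometry of the new C10=C1 alkene and the configuration at C8 are set in the same step by a single remote centre, C6. Because the conditions are acidic, neither epoxide can be present, so both must be installed afterwards on a diene, and four stereocentres then depend on conformational bias alone.
- Comparison: the chosen route carries the 4,5-epoxide in from a catalytic asymmetric step and closes the ring under neutral conditions, at the price of a longer endgame.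

Key step: step 8

Assumptions: acid 22 and bromopyruvic acid 15 are taken as purchased. The facial outcomes written for steps 8, 13 and 15 are the expected ones and are treated as uncertain in the closing section.

## Route

Step 1
Reactants: 1 geraniol
Product: 2 (2R,3R)-2,3-epoxygeraniol
Conditions: Ti(OiPr)4 (5 mol%), D-(−)-diethyl tartrate (7 mol%), tBuOOH, 4 Å MS, CH2Cl2, −20 °C
Reagents that add atoms: tert-butyl hydroperoxide, CC(C)(C)OO
Why: Sharpless asymmetric epoxidation; the titanium tartrate complex binds the allylic hydroxyl and delivers oxygen to one face of the C4=C5 alkene, and the D-(−)-tartrate is the ligand enantiomer that gives the (2R,3R)-epoxy alcohol, which becomes 4R,5R of the target. The remote trisubstituted alkene has no directing hydroxyl and should not react.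

Step 2
Reactants: 2 (2R,3R)-2,3-epoxygeraniol
Product: 3 (2S,3R)-3-methyl-3-(4-methylpent-3-en-1-yl)oxirane-2-carbaldehyde
Conditions: TEMPO (10 mol%), PhI(OAc)2, CH2Cl2, rt
Reagents that add atoms: none
Why: Nitroxyl-catalysed oxidation of a primary alcohol stops at the aldehyde and is mild enough for the epoxide and the alkene. No stereocentre is touched; the change of descriptor at the epoxide CH is only a change of priorities.

Step 3
Reactants: 3 (2S,3R)-3-methyl-3-(4-methylpent-3-en-1-yl)oxirane-2-carbaldehyde
Product: 4 (2R,3R)-3-ethenyl-2-methyl-2-(4-methylpent-3-en-1-yl)oxirane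
Conditions: Ph3PCH3Br, KN(SiMe3)2, THF, 0 °C; then 3, −78 → 0 °C
Reagents that add atoms: methyltriphenylphosphonium bromide, C[P+](c1ccccc1)(c1ccccc1)c1ccccc1.[Br-]
Why: Wittig methylenation with the non-stabilised ylide converts the epoxy aldehyde into the vinyl epoxide (C6=C7). The epoxide CH is not acidic enough to epimerise under these conditions.

Step 4
Reactants: 4 (2R,3R)-3-ethenyl-2-methyl-2-(4-methylpent-3-en-1-yl)oxirane
Product: 5 (2E)-5-[(2R,3R)-3-ethenyl-2-methyloxiran-2-yl]-2-methylpent-2-en-1-ol
Conditions: SeO2 (0.3 equiv), tBuOOH, CH2Cl2, 0 °C → rt
Reagents that add atoms: tert-butyl hydroperoxide, CC(C)(C)OO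
Why: Catalytic SeO2 allylic oxidation (ene reaction, then [2,3] shift) attacks the E-methyl group of a trisubstituted alkene, so C9 is hydroxylated and the 1(10)E geometry is kept. The vinyl group has only the epoxide C–H in the allylic position and should stay inert; any enal 6 formed by over-oxidation is carried into step 5.

Step 5
Reactants: 5 (2E)-5-[(2R,3R)-3-ethenyl-2-methyloxiran-2-yl]-2-methylpent-2-en-1-ol
Product: 6 (2E)-5-[(2R,3R)-3-ethenyl-2-methyloxiran-2-yl]-2-methylpent-2-enal
Conditions: MnO2 (excess), CH2Cl2, rt
Reagents that add atoms: none
Why: Oxidation of an allylic alcohol on activated MnO2 is neutral and selective, so the vinyl epoxide and the alkene geometry should survive.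

Step 6
Reactants: 6 (2E)-5-[(2R,3R)-3-ethenyl-2-methyloxiran-2-yl]-2-methylpent-2-enal; 7 nitromethane
Product: 10 (2R,3R)-3-ethenyl-2-methyl-2-[(3E,5E)-4-methyl-6-nitrohexa-3,5-dien-1-yl]oxirane, via nitro alcohol 8 (not isolated), via nitro mesylate 9 (not isolated)
Conditions: CH3NO2 (10 equiv), tetramethylguanidine (10 mol%), THF, 0 °C; evaporate; MsCl, Et3N, CH2Cl2, −20 → 0 °C
Reagents that add atoms: none
Why: Henry addition of the nitronate to the aldehyde (1,2-addition, the β-carbon of the enal being trisubstituted), then mesylation and E1cB loss of methanesulfonate give the conjugated E-nitroalkene; this adds C8 with its nitrogen. The carbinol centre of 8 is not controlled and disappears.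

Step 7
Reactants: 10 (2R,3R)-3-ethenyl-2-methyl-2-[(3E,5E)-4-methyl-6-nitrohexa-3,5-dien-1-yl]oxirane
Product: 11 (2R,3R)-3-ethenyl-2-methyl-2-[(3E)-4-methyl-6-nitrohex-3-en-1-yl]oxirane
Conditions: NaBH4, THF/MeOH, −20 → 0 °C; AcOH to pH 5 at 0 °C
Reagents that add atoms: none
Why: Conjugate reduction of a nitroalkene: hydride adds to C9, the carbon β to the nitro group, and the nitronate is protonated at C8 on work-up. The C1=C10 alkene is not part of the nitronate and keeps its E geometry; the more substituted δ-carbon is the less likely site of attack.

Step 8
Reactants: 11 (2R,3R)-3-ethenyl-2-methyl-2-[(3E)-4-methyl-6-nitrohex-3-en-1-yl]oxirane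
Product: 13 bridged isoxazoline (4R,5R,6S,1(10)E), via nitrile oxide 12 (not isolated)
Conditions: PhNCO (4 equiv), Et3N (0.3 equiv), toluene, 80 °C; 11 added by syringe pump over 24 h, final 0.002 M
Reagents that add atoms: none
Why: Et3N deprotonates the primary nitro group of 11, the nitronate oxygen adds to PhNCO and the adduct collapses to nitrile oxide 12 with loss of N-phenylcarbamic acid, which ends as diphenylurea and CO2 (Mukaiyama dehydration). The dipole then adds in a concerted, suprafacial [3+2] fashion to the vinyl group, C8 bonding to the terminal carbon C7 and the dipole oxygen to C6; the closest known reaction type is the intramolecular nitrile oxide–olefin cycloaddition in its bridged, macrocyclic mode. Two rings close: the isoxazoline (O, N, C8, C7, C6) by the cycloaddition itself, and the ten-membered carbocycle C1–C10 by the new C7–C8 bond, with C7 left as a one-carbon bridge (bridged mode, not fused mode). Regiochemistry needs no help, because oxygen at the substituted alkene carbon is the normal preference for a monosubstituted alkene and the fused alternative would need a nine-membered ring; the C1=C10 alkene cannot be reached within the molecule without forming a three- or four-membered ring and is a slow dipolarophile between molecules. The one new stereocentre, C6, is controlled by the adjacent epoxide carbon C5 and by the tether: the chain enters through C4, so C4 must lie on the face that the dipole attacks, and of the arrangements left the one with C5–H anti to the forming O–C6 bond and the epoxide C5–O bond near the alkene plane (the inside position of the inside-alkoxy model) should be favoured, which places O6 syn to the epoxide oxygen, that is 6S. The step needs cyclisation to beat dimerisation of 12, which is why 11 is fed slowly into a hot, very dilute solution; the E alkene and the trans-epoxide reduce the freedom of the tether and should help. The facial preference is an argument and not a certainty.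

Step 9
Reactants: 13 bridged isoxazoline (4R,5R,6S,1(10)E)
Product: 14 (4R,5R,6S)-4,5-epoxy-6-hydroxy-11,12,13-trinorgermacr-1(10)E-en-8-one
Conditions: Mo(CO)6, MeCN/H2O (10:1), 75 °C
Reagents that add atoms: water, O
Why: Zerovalent molybdenum cleaves the N–O bond reductively, and the β-hydroxy imine hydrolyses to the C8 ketone, which unmasks the aldol pattern. C6 is not touched, and the alkene and the epoxide are not reduced by this reagent.

Step 10
Reactants: 15 bromopyruvic acid
Product: 16 3-acetoxy-2-oxopropanoic acid
Conditions: KOAc (2.2 equiv), acetone, 0 °C → rt; then 1 M HCl, EtOAc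
Reagents that add atoms: potassium acetate, CC(=O)[O-].[K+]
Why: SN2 displacement of a bromide α to a ketone by carboxylate is fast. The first equivalent of acetate only deprotonates the acid, and acidification releases the keto acid, which is used fresh.

Step 11
Reactants: 14 (4R,5R,6S)-4,5-epoxy-6-hydroxy-11,12,13-trinorgermacr-1(10)E-en-8-one; 16 3-acetoxy-2-oxopropanoic acid
Product: 17 6-O-(3-acetoxy-2-oxopropanoyl) ester of 14
Conditions: DCC, DMAP (10 mol%), CH2Cl2, −20 → 0 °C
Reagents that add atoms: none
Why: Steglich esterification acylates the C6 hydroxyl with retention and tethers C11–C13 to the oxygen that will become the lactone oxygen. Low temperature and only catalytic DMAP are meant to limit dehydration of the β-hydroxy ketone.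

Step 12
Reactants: 17 6-O-(3-acetoxy-2-oxopropanoyl) ester of 14
Product: 20 (4R,5R,6S)-13-acetoxy-4,5-epoxy-8-oxogermacra-1(10)E,7(11)-dien-6,12-olide, via aldol lactone 18 (not isolated), via tertiary mesylate 19 (not isolated)
Conditions: Et3N, CH2Cl2, 0 °C → rt; then MsCl, Et3N, −20 → 0 °C
Reagents that add atoms: none
Why: Intramolecular aldol condensation: the C7 enol(ate) of the C8 ketone adds to the strongly electrophilic C11 ketone of the 1,2-dicarbonyl tether in a 5-exo-trig closure, while enolisation towards C9 is unproductive because it could only close a seven-membered ring. Mesylation of the tertiary hydroxyl and E1cB loss across C7–C11 then give the butenolide; the centres at C7 and C11 in 18 vanish and C6 is not touched.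

Step 13
Reactants: 20 (4R,5R,6S)-13-acetoxy-4,5-epoxy-8-oxogermacra-1(10)E,7(11)-dien-6,12-olide
Product: 21 (4R,5R,6S,8S)-13-acetoxy-4,5-epoxy-8-hydroxygermacra-1(10)E,7(11)-dien-6,12-olide
Conditions: NaBH4, CeCl3·7H2O, MeOH/CH2Cl2, −78 °C
Reagents that add atoms: none
Why: Luche reduction gives 1,2-addition to the enone carbonyl and leaves the lactone, the acetate and the epoxide alone. Hydride should arrive on the outer face of C8, away from the chain C9–C5 that spans the other face of the butenolide plane, which gives the 8S alcohol with C8–O syn to C6–O; this is a conformational argument.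

Step 14
Reactants: 21 (4R,5R,6S,8S)-13-acetoxy-4,5-epoxy-8-hydroxygermacra-1(10)E,7(11)-dien-6,12-olide; 22 (R)-3-chloro-2-hydroxy-2-methylpropanoic acid
Product: 23 8-O-[(R)-3-chloro-2-hydroxy-2-methylpropanoyl] ester of 21
Conditions: DCC, DMAP (20 mol%), CH2Cl2, 0 °C → rt
Reagents that add atoms: none
Why: Steglich esterification with retention at C8. The tertiary hydroxyl of 22 is a poor acyl acceptor, so self-condensation should be slow, and the chlorohydrin does not close without an alkoxide base.

Step 15
Reactants: 23 8-O-[(R)-3-chloro-2-hydroxy-2-methylpropanoyl] ester of 21
Product: 24 target CNP0255009.1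
Conditions: mCPBA, NaHCO3, CH2Cl2, 0 °C
Reagents that add atoms: 3-chloroperbenzoic acid, O=C(OO)c1cccc(Cl)c1
Why: Prilezhaev epoxidation; the trisubstituted C1=C10 alkene is the only electron-rich double bond, the butenolide alkene being deactivated. An E-cyclodecene exposes only its outer face, and in the crossed conformation expected for this ring type (C14 and C15 on the same side) that face should lead to the 1R,10R epoxide; syn addition to the E alkene gives the trans-epoxide.

## Compound list

1 | geraniol | CC(C)=CCC/C(C)=C/CO | starting material
2 | (2R,3R)-2,3-epoxygeraniol | CC(C)=CCC[C@@]1(C)O[C@@H]1CO | intermediate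
3 | (2S,3R)-3-methyl-3-(4-methylpent-3-en-1-yl)oxirane-2-carbaldehyde | CC(C)=CCC[C@@]1(C)O[C@@H]1C=O | intermediate
4 | (2R,3R)-3-ethenyl-2-methyl-2-(4-methylpent-3-en-1-yl)oxirane | CC(C)=CCC[C@@]1(C)O[C@@H]1C=C | intermediate
5 | (2E)-5-[(2R,3R)-3-ethenyl-2-methyloxiran-2-yl]-2-methylpent-2-en-1-ol | OC/C(C)=C/CC[C@@]1(C)O[C@@H]1C=C | intermediate
6 | (2E)-5-[(2R,3R)-3-ethenyl-2-methyloxiran-2-yl]-2-methylpent-2-enal | O=C/C(C)=C/CC[C@@]1(C)O[C@@H]1C=C | intermediate
7 | nitromethane | C[N+](=O)[O-] | starting material
8 | (3E)-6-[(2R,3R)-3-ethenyl-2-methyloxiran-2-yl]-3-methyl-1-nitrohex-3-en-2-ol, both carbinol epimers | [O-][N+](=O)CC(O)/C(C)=C/CC[C@@]1(C)O[C@@H]1C=C | intermediate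
9 | methanesulfonate of 8 | [O-][N+](=O)CC(OS(C)(=O)=O)/C(C)=C/CC[C@@]1(C)O[C@@H]1C=C | intermediate
10 | (2R,3R)-3-ethenyl-2-methyl-2-[(3E,5E)-4-methyl-6-nitrohexa-3,5-dien-1-yl]oxirane | [O-][N+](=O)/C=C/C(C)=C/CC[C@@]1(C)O[C@@H]1C=C | intermediate
11 | (2R,3R)-3-ethenyl-2-methyl-2-[(3E)-4-methyl-6-nitrohex-3-en-1-yl]oxirane | [O-][N+](=O)CC/C(C)=C/CC[C@@]1(C)O[C@@H]1C=C | intermediate
12 | (3E)-6-[(2R,3R)-3-ethenyl-2-methyloxiran-2-yl]-3-methylhex-3-enenitrile oxide | [O-][N+]#CC/C(C)=C/CC[C@@]1(C)O[C@@H]1C=C | intermediate
13 | bridged isoxazoline: 2-isoxazoline with C8 as its C=N carbon, C7 as its CH2 and C6 as its O-bearing carbon, spanned from C8 to C6 by the chain C9–C10(CH3)=C1–C2–C3–C4(CH3)–C5 with the 4,5-epoxide; 4R,5R,6S,1(10)E | N1=C2C/C(C)=C/CC[C@@]3(C)O[C@@H]3[C@H](C2)O1 | intermediate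
14 | (4R,5R,6S)-4,5-epoxy-6-hydroxy-11,12,13-trinorgermacr-1(10)E-en-8-one (ten-membered ring ketone with methyls on C4 and C10) | O=C1C/C(C)=C/CC[C@@]2(C)O[C@@H]2[C@@H](O)C1 | intermediate
15 | bromopyruvic acid (3-bromo-2-oxopropanoic acid) | OC(=O)C(=O)CBr | starting material
16 | 3-acetoxy-2-oxopropanoic acid | CC(=O)OCC(=O)C(=O)O | intermediate
17 | 6-O-(3-acetoxy-2-oxopropanoyl) ester of 14 | O=C1C/C(C)=C/CC[C@@]2(C)O[C@@H]2[C@@H](OC(=O)C(=O)COC(C)=O)C1 | intermediate
18 | aldol lactone: (4R,5R,6S)-13-acetoxy-4,5-epoxy-11-hydroxy-8-oxogermacr-1(10)E-en-6,12-olide, C7 and C11 not controlled | CC(=O)OCC1(O)C2C(=O)C/C(C)=C/CC[C@@]3(C)O[C@@H]3[C@H]2OC1=O | intermediate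
19 | 11-O-methanesulfonate of 18 | CC(=O)OCC1(OS(C)(=O)=O)C2C(=O)C/C(C)=C/CC[C@@]3(C)O[C@@H]3[C@H]2OC1=O | intermediate
20 | (4R,5R,6S)-13-acetoxy-4,5-epoxy-8-oxogermacra-1(10)E,7(11)-dien-6,12-olide | CC(=O)OCC1=C2C(=O)C/C(C)=C/CC[C@@]3(C)O[C@@H]3[C@H]2OC1=O | intermediate
21 | (4R,5R,6S,8S)-13-acetoxy-4,5-epoxy-8-hydroxygermacra-1(10)E,7(11)-dien-6,12-olide | CC(=O)OCC1=C2[C@@H](O)C/C(C)=C/CC[C@@]3(C)O[C@@H]3[C@H]2OC1=O | intermediate
22 | (R)-3-chloro-2-hydroxy-2-methylpropanoic acid | OC(=O)[C@@](C)(O)CCl | starting material
23 | (4R,5R,6S,8S)-13-acetoxy-8-[(2R)-3-chloro-2-hydroxy-2-methylpropanoyloxy]-4,5-epoxygermacra-1(10)E,7(11)-dien-6,12-olide | CC(=O)OCC1=C2[C@@H](OC(=O)[C@@](C)(O)CCl)C/C(C)=C/CC[C@@]3(C)O[C@@H]3[C@H]2OC1=O | intermediate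
24 | CNP0255009.1: (1R,4R,5R,6S,8S,10R)-13-acetoxy-8-[(2R)-3-chloro-2-hydroxy-2-methylpropanoyloxy]-1,10:4,5-diepoxygermacr-7(11)-en-6,12-olide | CC(=O)OCC1=C2[C@@H](OC(=O)[C@@](C)(O)CCl)C[C@@]3(C)O[C@@H]3CC[C@@]3(C)O[C@@H]3[C@H]2OC1=O | target

## Step count and least certain steps

Total step count: 15. Longest linear sequence: 14 steps (steps 1–9 and 11–15, from 1 to 24); step 10 is a one-step side branch.

**Step 8 (key step).** The most likely failure is that closure of the strained ten-membered bicycle is slower than the bimolecular reactions of the short-lived dipole, so that dimerisation and oligomerisation of the nitrile oxide consume the material even at high dilution. The second uncertainty, the face of C6, is treated under step 11. The fallback changes the dipole. Starting from 11, silylation (Me3SiCl, Et3N, benzene) would give the silyl nitronate F1, a 1,3-dipole that does not dimerise and can therefore be heated for a long time at high dilution. Intramolecular silyl nitronate–olefin cycloaddition, with the same regiochemistry (oxygen to C6, C8 to C7), would give the N-silyloxy isoxazolidine F2. Mild acid or fluoride then eliminates silanol and returns to the route at isoxazoline 13.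

**Step 12.** The C7 enolate that must attack C11 also has the C6 keto-carboxylate in the β-position, and E1cB loss of that good leaving group may outrun the aldol closure. Enolisation towards C9 can also move the C1=C10 alkene into conjugation. The fallback forms the C7–C11 bond while the C6 oxygen is still locked in the isoxazoline and cannot leave. Starting from 13, deprotonation at C7 (LiN(iPr)2, THF, −78 °C; the ring carbon syn to the isoxazoline oxygen is the kinetic site) and addition to ethyl 3-acetoxy-2-oxopropanoate F5 (from ethyl bromopyruvate and KOAc, as in step 10) would give the C7 adduct F6. N–O cleavage with Mo(CO)6 as in step 9 would release the hydroxy ketone ester F7, whose C6 hydroxyl should close onto the ethyl ester. This comes back to the route at aldol lactone 18, which is dehydrated to 20 as in the second half of step 12.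

**Step 11.** A carbodiimide coupling acylates with retention, so any shortfall in facial selectivity from step 8 is fixed into the ester at this point and cannot be corrected later; slow acylation of the hindered β-ketol with competing loss of water is the second concern. The fallback uses the other epimer productively. The C6-epimeric cycloadduct F3 would be separated, cleaved with Mo(CO)6 to the 6R hydroxy ketone F4 and esterified with 16 under Mitsunobu conditions (PPh3, diisopropyl azodicarboxylate, THF, 0 °C). This inverts C6 and comes back to the route at 17.

**Step 13.** Facial selectivity at C8 depends on which conformation of the ten-membered ring is reduced, so hydride delivery to the other face, giving the 8R alcohol, is the likely failure; conjugate reduction of the enedione-like system is a lesser one. The fallback accepts the other epimer. Starting from 20, the 8R alcohol F8 would be esterified directly with 22 under Mitsunobu conditions (PPh3, diisopropyl azodicarboxylate), where the carboxylic acid is the only acidic partner; inversion at C8 returns to the route at 23.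

**Step 15.** The peracid may attack the other accessible conformer of the C1=C10 alkene and give the 1S,10S epoxide. The 3-chlorobenzoic acid formed may also trigger transannular opening of the 4,5-epoxide by the alkene before it is consumed. The fallback replaces conformational control by delivery from a hydroxyl. Starting from 21, in which the C8 hydroxyl is homoallylic to C1=C10, epoxidation with VO(acac)2 and tBuOOH should place oxygen on the face of C10 syn to O8, which is the face required, and give diepoxy alcohol F9. Acylation with 22 (DCC, DMAP) then comes back to the route at 24.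

## Further compounds

F1 | step 8 | trimethylsilyl nitronate of 11 | C[Si](C)(C)O[N+]([O-])=CC/C(C)=C/CC[C@@]1(C)O[C@@H]1C=C
F2 | step 8 | N-(trimethylsilyloxy)isoxazolidine, the 8,N-dihydro N-silyloxy form of 13, C8 not controlled | C[Si](C)(C)ON1C2C/C(C)=C/CC[C@@]3(C)O[C@@H]3[C@H](C2)O1
F3 | step 11 | C6 epimer of 13 (4R,5R,6R) | N1=C2C/C(C)=C/CC[C@@]3(C)O[C@@H]3[C@@H](C2)O1
F4 | step 11 | C6 epimer of 14 (4R,5R,6R) | O=C1C/C(C)=C/CC[C@@]2(C)O[C@@H]2[C@H](O)C1
F5 | step 12 | ethyl 3-acetoxy-2-oxopropanoate | CCOC(=O)C(=O)COC(C)=O
F6 | step 12 | 13 carrying at C7 the group C(OH)(CH2OAc)CO2Et, C7 and C11 not controlled | N1=C2C/C(C)=C/CC[C@@]3(C)O[C@@H]3[C@H](C2C(O)(COC(C)=O)C(=O)OCC)O1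
F7 | step 12 | 14 carrying at C7 the group C(OH)(CH2OAc)CO2Et, C7 and C11 not controlled | CCOC(=O)C(O)(COC(C)=O)C1C(=O)C/C(C)=C/CC[C@@]2(C)O[C@@H]2[C@H]1O
F8 | step 13 | C8 epimer of 21 (4R,5R,6S,8R) | CC(=O)OCC1=C2[C@H](O)C/C(C)=C/CC[C@@]3(C)O[C@@H]3[C@H]2OC1=O
F9 | step 15 | (1R,4R,5R,6S,8S,10R)-13-acetoxy-1,10:4,5-diepoxy-8-hydroxygermacr-7(11)-en-6,12-olide | CC(=O)OCC1=C2[C@@H](O)C[C@@]3(C)O[C@@H]3CC[C@@]3(C)O[C@@H]3[C@H]2OC1=O
A1 | alternative 1 | cyclodecadienol with a 2-substituted allyl branch on C7 | C=C(CO[Si](C)(C)C(C)(C)C)[C@@H]2[C@@H](OCOC)C/C(C)=C/CC/C(C)=C/[C@H]2O
A2 | alternative 1 | thirteen-membered diallylic ether (O between C6 and C12) | O1C/C(CO[Si](C)(C)C(C)(C)C)=C/[C@@H](OCOC)C/C(C)=C/CC/C(C)=C/C1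
A3 | alternative 2 | cyclodecenone ketal | O1CCOC12[C@@H](O[Si](C)(C)C(C)(C)C)C/C(C)=C/CC[C@@H](C)CC2=O
A4 | alternative 2 | trans-decalin hydroxy acid with C1–C6 bond, C10 carboxyl and C6 hydroxyl | OC(=O)[C@@]1(C)C[C@H](O[Si](C)(C)C(C)(C)C)C2(OCCO2)[C@]3(O)C[C@H](C)CC[C@@H]13
A5 | alternative 3 | 8-hydroxy germacradienolide | CC(=O)OCC1=C2[C@@H](O)C/C(C)=C/CC/C(C)=C/[C@H]2OC1=O
A6 | alternative 3 | allylsilane aldehyde with complete butenolide, silyl-bearing C1 not controlled | CC(=O)OCC1=C(C=O)[C@@H](/C=C(C)/CCC([Si](C)(C)C)C(C)=C)OC1=O
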